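# Total synthesis of (−)-carinol

**Assumption:** the SMILES is read as (2S,3S)-carinol, the diol that results from opening (3S,4S)-nortrachelogenin. Aryl bromide 4 and arylacetic acid 8 are taken as catalogue items.

## Retrosynthetic overview

1. Carinol 13 ⇒ debenzylation and LiAlH4 lactone opening ⇒ trans-lactone 11, which is (3S,4S)-O,O'-dibenzylnortrachelogenin.
2. Key disconnection is the quaternary C3–CH2Ar bond of 11. It comes from a visible-light, doubly decarboxylative radical cross-coupling of α-hydroxy-α-carboxy lactone 7 with benzylic N-acyloxyphthalimide 10, with C4 directing the face.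
3. 7 ⇒ Ar–CH2 bond formed by Cu-catalysed ArMgBr opening of cyclopropane-fused lactone 3, in-situ enolate hydroxylation, then saponification.
4. 3 ⇒ (R)-epichlorohydrin 1 (the only source of chirality) + diethyl malonate 2.
5. Ring order: cyclopropane, then γ-lactone (both in step 1). The cyclopropane is spent in step 2. The lactone is the stereo-template in step 5 and is opened in step 6, so the target is acyclic.

## Route

**Step 1**
- Reactants: 1 (R)-epichlorohydrin; 2 diethyl malonate
- Product: 3 ethyl (1S,5R)-2-oxo-3-oxabicyclo[3.1.0]hexane-1-carboxylate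
- Conditions: NaOEt (1.05 equiv), EtOH, 0 °C → reflux, 16 h
- Reagents that add atoms: diethyl malonate (2), CCOC(=O)CC(=O)OCC
- Why: In this malonate–epichlorohydrin annulation (epoxide opening, epoxide re-formation by chloride displacement, 3-exo-tet cyclopropanation, lactonisation), the purchased stereocentre is inverted once in the intramolecular SN2 to become C5 (R), and C1 (S) is forced by the cis ring fusion.

**Step 2**
- Reactants: 3; 4 1-(benzyloxy)-4-bromo-2-methoxybenzene (as its Grignard reagent); 5 (±)-trans-3-phenyl-2-(phenylsulfonyl)oxaziridine (racemic Davis reagent)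
- Product: 6 ethyl (3RS,4S)-4-[4-(benzyloxy)-3-methoxybenzyl]-3-hydroxy-2-oxotetrahydrofuran-3-carboxylate (C3 epimer mixture)
- Conditions: 4, Mg, THF, 40 °C; add to 3, CuI (15 mol %), THF, −30 °C, 2 h; then 5 (1.5 equiv), −78 → 0 °C; aq NH4Cl
- Reagents that add atoms: 4 (aryl group), COc1cc(Br)ccc1OCc1ccccc1; 5 (oxygen atom), O=S(=O)(c1ccccc1)N1OC1c1ccccc1
- Why: Cu-catalysed homoconjugate addition of the aryl Grignard attacks the unsubstituted cyclopropane CH2 of the doubly activated ring and leaves the C–H stereocentre untouched (now C4, S only by CIP ranking), and the resulting magnesium malonate-type enolate is hydroxylated in situ (Davis oxidation), where the C3 configuration does not matter because step 5 erases it.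

**Step 3**
- Reactants: 6
- Product: 7 (3RS,4S)-4-[4-(benzyloxy)-3-methoxybenzyl]-3-hydroxy-2-oxotetrahydrofuran-3-carboxylic acid
- Conditions: LiOH (4 equiv), THF/H2O, 0 °C → rt; then 2 M HCl (pH 1), EtOAc, rt, 2 h
- Reagents that add atoms: water/lithium hydroxide (acid oxygen), O and [Li+].[OH-]
- Why: Saponification cleaves the ethyl ester (and transiently the lactone) and acidification re-closes the five-membered lactone on either carboxyl, which only affects the disposable C3 centre, while C4 is β to the carbonyls and cannot epimerise.

**Step 4**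
- Reactants: 8 [4-(benzyloxy)-3-methoxyphenyl]acetic acid; 9 N-hydroxyphthalimide
- Product: 10 1,3-dioxoisoindolin-2-yl [4-(benzyloxy)-3-methoxyphenyl]acetate
- Conditions: DIC (1.1 equiv), DMAP (5 mol %), CH2Cl2, rt, 3 h
- Reagents that add atoms: N-hydroxyphthalimide (9), ON1C(=O)c2ccccc2C1=O
- Why: Carbodiimide (Steglich-type) esterification gives a crystalline redox-active ester, and no stereocentre is involved.

**Step 5 (key step)**
- Reactants: 7; 10 (1.5 equiv)
- Product: 11 (3S,4S)-3,4-bis[4-(benzyloxy)-3-methoxybenzyl]-3-hydroxydihydrofuran-2(3H)-one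
- Conditions: Ir[dF(CF3)ppy]2(dtbbpy)PF6 (2 mol %), CsHCO3 (1.05 equiv), degassed DMSO (0.05 M), 450 nm LEDs, 20 °C, 16 h
- Reagents that add atoms: 10 (ArCH2 unit), O=C(Cc1ccc(OCc2ccccc2)c(OC)c1)ON1C(=O)c2ccccc2C1=O
- Why: Proposed new method: this is a redox-neutral, metal-free, doubly decarboxylative C(sp3)–C(sp3) radical cross-coupling in which excited Ir(III) (about +1.2 V) oxidises the caesium α-hydroxycarboxylate of 7 and CO2 loss gives, site-specifically, the planar captodative (ketyl-type) lactone C3 radical without passing through the configurationally labile α-keto lactone; the Ir(II) formed (−1.37 V) reduces 10, which fragments to CO2, phthalimide anion and the primary benzylic radical; the hindered tertiary radical self-couples slowly, accumulates (persistent-radical effect) and captures the transient benzyl radical on the face anti to the C4 arylmethyl group, so the purchased centre sets the quaternary carbinol as 3S (trans-dibenzyl, dr ≥ 5:1 expected, minor epimer removed by chromatography); the closest known reaction types are photoredox ketyl–benzyl radical cross-coupling of α-keto esters, photoredox decarboxylation of α-oxy acids (decarboxylative Giese chemistry) and reductive fragmentation of N-acyloxyphthalimides.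

**Step 6**
- Reactants: 11
- Product: 12 (2S,3S)-2,3-bis[4-(benzyloxy)-3-methoxybenzyl]butane-1,2,4-triol
- Conditions: LiAlH4 (3 equiv), THF, 0 °C → rt; Rochelle-salt work-up
- Reagents that add atoms: none
- Why: LiAlH4 reduces the γ-lactone to the 1,4-diol, neither stereocentre is enolisable (one is quaternary, the other is β to the carbonyl), and the benzyl ethers are inert.

**Step 7**
- Reactants: 12
- Product: 13 (−)-carinol, (2S,3S)-2,3-bis(4-hydroxy-3-methoxybenzyl)butane-1,2,4-triol
- Conditions: H2 (1 atm), 10 % Pd/C, EtOH–EtOAc, rt
- Reagents that add atoms: none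
- Why: Catalytic hydrogenolysis removes both aryl benzyl ethers, the tertiary alcohol is homobenzylic rather than benzylic so it survives, and no stereocentre is touched.

## Compound list

| No. | Name | SMILES | Role |
|---|---|---|---|
| 1 | (R)-epichlorohydrin | ClC[C@H]1CO1 | starting material |
| 2 | diethyl malonate | CCOC(=O)CC(=O)OCC | starting material |
| 3 | ethyl (1S,5R)-2-oxo-3-oxabicyclo[3.1.0]hexane-1-carboxylate | CCOC(=O)[C@]12C[C@H]1COC2=O | intermediate |
| 4 | 1-(benzyloxy)-4-bromo-2-methoxybenzene | COc1cc(Br)ccc1OCc1ccccc1 | starting material |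
| 5 | (±)-trans-3-phenyl-2-(phenylsulfonyl)oxaziridine | O=S(=O)(c1ccccc1)N1OC1c1ccccc1 | starting material (racemic reagent, O donor) |
| 6 | ethyl (3RS,4S)-4-[4-(benzyloxy)-3-methoxybenzyl]-3-hydroxy-2-oxotetrahydrofuran-3-carboxylate | CCOC(=O)C1(O)[C@@H](Cc2ccc(OCc3ccccc3)c(OC)c2)COC1=O | intermediate |
| 7 | (3RS,4S)-4-[4-(benzyloxy)-3-methoxybenzyl]-3-hydroxy-2-oxotetrahydrofuran-3-carboxylic acid | OC(=O)C1(O)[C@@H](Cc2ccc(OCc3ccccc3)c(OC)c2)COC1=O | intermediate |
| 8 | [4-(benzyloxy)-3-methoxyphenyl]acetic acid | COc1cc(CC(=O)O)ccc1OCc1ccccc1 | starting material |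
| 9 | N-hydroxyphthalimide | ON1C(=O)c2ccccc2C1=O | starting material (reagent) |
| 10 | 1,3-dioxoisoindolin-2-yl [4-(benzyloxy)-3-methoxyphenyl]acetate | O=C(Cc1ccc(OCc2ccccc2)c(OC)c1)ON1C(=O)c2ccccc2C1=O | intermediate |
| 11 | (3S,4S)-3,4-bis[4-(benzyloxy)-3-methoxybenzyl]-3-hydroxydihydrofuran-2(3H)-one | O=C1OC[C@H](Cc2ccc(OCc3ccccc3)c(OC)c2)[C@@]1(O)Cc1ccc(OCc2ccccc2)c(OC)c1 | intermediate |
| 12 | (2S,3S)-2,3-bis[4-(benzyloxy)-3-methoxybenzyl]butane-1,2,4-triol | COc1cc(C[C@@H](CO)[C@](O)(CO)Cc2ccc(OCc3ccccc3)c(OC)c2)ccc1OCc1ccccc1 | intermediate |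
| 13 | (−)-carinol | COc1cc(C[C@@H](CO)[C@](O)(CO)Cc2ccc(O)c(OC)c2)ccc1O | target |

## Step count

- Total steps: 7
- Longest linear sequence: 6 (1 → 3 → 6 → 7 → 11 → 12 → 13). Step 4 is a one-step side branch.

## Steps most likely to fail

1. **Step 5 (new cross-coupling).**
   - Risks: bibenzyl formation may starve the lactone radical. The ketyl-type radical may be over-oxidised to the α-keto lactone. The dr may be modest.
   - Fallback (known chemistry, one extra step): thermally decarboxylate 7 to the α-hydroxy-β-arylmethyl lactone. Then form the lithium alkoxide–enolate dianion (LDA, 2.2 equiv, THF/DMPU, −78 °C) and alkylate it with 4-(benzyloxy)-3-methoxybenzyl bromide. This is the established anti-selective enolate benzylation that gives trachelogenin-type trans lactones, and it also leads to 11.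

2. **Step 2 (tandem opening and hydroxylation).**
   - Risks: the stabilised magnesium enolate may react sluggishly with 5, or add to the sulfonimine by-product.
   - Fallback: separate the two events and change the oxygenation chemistry. Quench and isolate the malonate-type lactone, then acyloxylate its sodium enolate with dibenzoyl peroxide. The benzoate falls off in step 3, so 7 is reached unchanged.

3. **Step 3 (saponification and relactonisation).**
   - Risks: relactonisation may be incomplete, or the hydroxymalonic half-acid may decarboxylate prematurely on work-up.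
   - Fallback: change the ester strategy from the start. Use di-tert-butyl malonate in step 1 so that the tert-butyl ester analogue of 6 is unmasked with TFA/CH2Cl2. The lactone is then never opened and the material never sees aqueous base.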